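**Retrosynthetic overview**

1. Ester C–O bond last: the target comes from 4β,6α-dihydroxydauc-7-en-9-one and a protected (E)-p-coumaric acid.
2. Both rings come from an acyclic farnesane chain in one cation–olefin bicyclization. It makes the two C–C bonds the daucane cyclase makes, by anti addition across the 6E-olefin through the tertiary C7 cation: C6–C10 (five-membered ring, first) and C1–C7 (seven-membered ring, second).
3. The cascade is triggered at the C10 isopropyl ketone, which gives the 4-carbinol directly, and ended by a 2-ethoxydiene, which gives the 7-en-9-one.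
4. The chain is joined at C5–C6 by an enantioselective Ni/Cr coupling of an E-alkenyl iodide with a Z-dienal; this carbinol carbon is the only stereocentre made before the cyclization and steers the other three.
5. Fragments: propargyl alcohol + 3-methylbutan-2-one, and but-2-yn-1-ol + an ethoxyvinylstannane.

Assumption: acyclic intermediates are numbered as in farnesane (its C1, C2, C5, C6, C7, C10 become daucane C10, C9, C6, C5, C1, C4), and in step 7 the ligand enantiomer used is the one that gives the 8R silyl ether (assigned once by Mosher analysis of a desilylated sample).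

**Route**

Step 1
Reactants: 1 prop-2-yn-1-ol
Product: 3 (E)-3-iodo-2-methylprop-2-en-1-ol, via alkenylalane 2 (not isolated)
Conditions: AlMe3 (3 equiv), Cp2ZrCl2 (0.3 equiv), CH2Cl2, 0 °C → rt; then I2, THF, −30 → 0 °C; aq. K2CO3
Reagents that add atoms: trimethylaluminium C[Al](C)C; iodine [I][I]
Why: Negishi zirconium-catalysed carboalumination adds Me and Al syn across the alkyne with Me on the internal carbon, and iodinolysis of the C–Al bond with retention leaves I cis to CH3 (E).

Step 2
Reactants: 3 (E)-3-iodo-2-methylprop-2-en-1-ol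
Product: 4 (E)-3-bromo-1-iodo-2-methylprop-1-ene
Conditions: CBr4, PPh3, CH2Cl2, 0 °C
Reagents that add atoms: tetrabromomethane BrC(Br)(Br)Br
Why: Appel reaction; bromide displaces the alkoxyphosphonium group at the primary allylic carbon (SN2) and the vinyl iodide geometry is untouched.

Step 3
Reactants: 4 (E)-3-bromo-1-iodo-2-methylprop-1-ene; 5 3-methylbutan-2-one
Product: 7 (E)-7-iodo-2,6-dimethylhept-6-en-3-one, via lithium enolate 6 (not isolated)
Conditions: 5 (1.3 equiv), LiN(iPr)2, THF, −78 °C; then 4, −78 → −30 °C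
Reagents that add atoms: lithium diisopropylamide CC(C)N([Li])C(C)C (lithium in 6 only)
Why: kinetic enolate alkylation; the base deprotonates only the CH3 side of 5 and enolate 6 displaces the allylic bromide (SN2) without touching the vinyl iodide.

Step 4
Reactants: 8 but-2-yn-1-ol
Product: 10 (Z)-3-iodobut-2-en-1-ol, via cyclic alkenylaluminate 9 (not isolated)
Conditions: NaAlH2(OCH2CH2OMe)2, THF, 0 °C → rt; then I2, −78 → 0 °C
Reagents that add atoms: sodium bis(2-methoxyethoxy)aluminium dihydride [Na+].[H][Al-]([H])(OCCOC)OCCOC (in 9 only); iodine [I][I]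
Why: hydroxyl-directed trans-hydroalumination puts aluminium on C3 cis to the CH2O group (cyclic aluminate 9), and iodinolysis with retention gives the Z iodide.

Step 5
Reactants: 10 (Z)-3-iodobut-2-en-1-ol
Product: 11 (Z)-3-iodobut-2-enal
Conditions: MnO2, CH2Cl2, rt, dark
Reagents that add atoms: none
Why: allylic oxidation on MnO2 is neutral and stops at the aldehyde, so the Z geometry and the C–I bond survive.

Step 6
Reactants: 11 (Z)-3-iodobut-2-enal; 12 tributyl(1-ethoxyvinyl)stannane
Product: 13 (2Z)-4-ethoxy-3-methylpenta-2,4-dienal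
Conditions: Pd(PPh3)4 (5 mol%), CuI (10 mol%), DMF, rt, dark; Et3N-treated silica
Reagents that add atoms: none
Why: Stille cross-coupling replaces iodide by the 1-ethoxyvinyl group with retention; the enol ether is the masked C9 ketone and the later π-terminator, and the Z geometry is the one the seven-membered ring needs.

Step 7
Reactants: 7 (E)-7-iodo-2,6-dimethylhept-6-en-3-one; 13 (2Z)-4-ethoxy-3-methylpenta-2,4-dienal
Product: 14 (6E,8R,9Z)-11-ethoxy-2,6,10-trimethyl-8-[(triethylsilyl)oxy]dodeca-6,9,11-trien-3-one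
Conditions: CrCl2 (10 mol%), N-[2-(4-isopropyl-4,5-dihydro-1,3-oxazol-2-yl)-6-methylphenyl]methanesulfonamide (12 mol%), 1,8-bis(dimethylamino)naphthalene (12 mol%), NiCl2·(2,9-dimethyl-1,10-phenanthroline) (2 mol%), Mn (2 equiv), LiCl, TESCl (1.5 equiv), MeCN, rt
Reagents that add atoms: chlorotriethylsilane CC[Si](Cl)(CC)CC
Why: catalytic asymmetric Nozaki–Hiyama–Kishi coupling; the alkenyl group passes from nickel to chromium with retention of E and adds to the aldehyde only (ketone and enol ether untouched), the sulfonamide-bound chromium selects the aldehyde face to set C8 as R, and TESCl frees the chromium and caps the alkoxide.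

Step 8
Reactants: 14 (6E,8R,9Z)-11-ethoxy-2,6,10-trimethyl-8-[(triethylsilyl)oxy]dodeca-6,9,11-trien-3-one
Product: 17 4β,6α-dihydroxydauc-7-en-9-one, via O-ethyl oxocarbenium aluminate 15 (not isolated), via 6-O-triethylsilyl keto alcohol 16 (not isolated)
Conditions: MeAlCl2 (1.5 equiv), CH2Cl2, −78 → −40 °C, 14 added by syringe pump (final 0.003 M); then 1 M aq. HCl, THF, 0 °C → rt
Reagents that add atoms: water O (ketone oxygen of 17); methylaluminium dichloride C[Al](Cl)Cl (in 15 only)
Why: Proposed new method: the ketone–MeAlCl2 complex is attacked 5-endo by C6 of the 6E-olefin (C6–C10, five-membered ring) while the 2-ethoxydiene adds through C1 to the developing tertiary C7 cation from the opposite face (C1–C7, seven-membered ring), an anti addition that gives the trans ring fusion (5α-H, 1β-CH3); allylic 1,3-strain holds the C–H of the 8R centre in the olefin plane so the diene arm and the ketone use opposite faces and the 6α-oxygen ends cis to 5-H, the isopropyl group turns away from that arm so the carbinol is 4β-OH, and hydrolysis of the O-ethyl oxocarbenium and of the silyl ether gives 17; the closest known reaction types are the MeAlCl2-promoted ketone-initiated cation–olefin (Prins) cyclization of γ,δ-unsaturated ketones and polyene cyclizations ended by enol ethers.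

Step 9
Reactants: 17 4β,6α-dihydroxydauc-7-en-9-one; 18 (E)-4-acetoxycinnamic acid
Product: 20 (3R,3aS,4S,8aR)-3-hydroxy-6,8a-dimethyl-7-oxo-3-(propan-2-yl)-1,2,3,3a,4,7,8,8a-octahydroazulen-4-yl (2E)-3-(4-hydroxyphenyl)prop-2-enoate, via aryl acetate 19 (not isolated)
Conditions: 18 (1.3 equiv), DCC, DMAP (cat.), CH2Cl2, 0 °C → rt; then pyrrolidine, 0 °C
Reagents that add atoms: none
Why: Steglich esterification acylates only the secondary allylic 6-OH (the tertiary 4-OH is inert) with no change at C6, and pyrrolidine then cleaves the aryl acetate by aminolysis much faster than it attacks the cinnamate or the enone.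

**Compound list**

1 | prop-2-yn-1-ol | C#CCO | starting material
2 | (E)-alkenylalane, Me2Al–CH=C(CH3)–CH2–O–AlMe2 | C[Al](C)OC/C(C)=C/[Al](C)C | intermediate
3 | (E)-3-iodo-2-methylprop-2-en-1-ol | OC/C(C)=C/I | intermediate
4 | (E)-3-bromo-1-iodo-2-methylprop-1-ene | BrC/C(C)=C/I | intermediate
5 | 3-methylbutan-2-one | CC(=O)C(C)C | starting material
6 | lithium 3-methylbut-1-en-2-olate | C=C(O[Li])C(C)C | intermediate
7 | (E)-7-iodo-2,6-dimethylhept-6-en-3-one | CC(C)C(=O)CC/C(C)=C/I | intermediate
8 | but-2-yn-1-ol | CC#CCO | starting material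
9 | sodium cyclic alkenylaluminate (five-membered ring Al–O–CH2–CH=C(CH3), two 2-methoxyethoxy groups on Al) | CC1=CCO[Al-]1(OCCOC)OCCOC.[Na+] | intermediate
10 | (Z)-3-iodobut-2-en-1-ol | C/C(I)=C/CO | intermediate
11 | (Z)-3-iodobut-2-enal | C/C(I)=C/C=O | intermediate
12 | tributyl(1-ethoxyvinyl)stannane | C=C(OCC)[Sn](CCCC)(CCCC)CCCC | starting material
13 | (2Z)-4-ethoxy-3-methylpenta-2,4-dienal | C=C(OCC)/C(C)=C\C=O | intermediate
14 | (6E,8R,9Z)-11-ethoxy-2,6,10-trimethyl-8-[(triethylsilyl)oxy]dodeca-6,9,11-trien-3-one | C=C(OCC)/C(C)=C\[C@H](O[Si](CC)(CC)CC)/C=C(\C)CCC(=O)C(C)C | intermediate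
15 | bicyclic zwitterion: daucane skeleton, C9=O(+)–Et, 4-O–AlMeCl2(−), 6-OTES | CC1=C[C@H](O[Si](CC)(CC)CC)[C@@H]2[C@](C)(CC[C@@]2(O[Al-](C)(Cl)Cl)C(C)C)CC1=[O+]CC | intermediate
16 | 4β-hydroxy-6α-[(triethylsilyl)oxy]dauc-7-en-9-one | CC1=C[C@H](O[Si](CC)(CC)CC)[C@@H]2[C@](C)(CC[C@@]2(O)C(C)C)CC1=O | intermediate
17 | 4β,6α-dihydroxydauc-7-en-9-one (3R,3aS,4S,8aR with the locants of the target name) | CC1=C[C@H](O)[C@@H]2[C@](C)(CC[C@@]2(O)C(C)C)CC1=O | intermediate
18 | (E)-4-acetoxycinnamic acid | CC(=O)Oc1ccc(/C=C/C(=O)O)cc1 | starting material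
19 | 4β-hydroxy-9-oxodauc-7-en-6α-yl (E)-3-(4-acetoxyphenyl)prop-2-enoate | CC1=C[C@H](OC(=O)/C=C/c2ccc(OC(C)=O)cc2)[C@@H]2[C@](C)(CC[C@@]2(O)C(C)C)CC1=O | intermediate
20 | (3R,3aS,4S,8aR)-3-hydroxy-6,8a-dimethyl-7-oxo-3-(propan-2-yl)-1,2,3,3a,4,7,8,8a-octahydroazulen-4-yl (2E)-3-(4-hydroxyphenyl)prop-2-enoate | CC1=C[C@H](OC(=O)/C=C/c2ccc(O)cc2)[C@@H]2[C@](C)(CC[C@@]2(O)C(C)C)CC1=O | target

**Step count and risks**

Total steps: 9. Longest linear sequence: 6 (steps 1–3 then 7–9, or steps 4–6 then 7–9).

Most likely to fail: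

Step 8. The doubly allylic silyl ether may ionise, the C7 cation may undergo a 1,2-shift or take chloride before the diene arrives, or the cis-fused isomer may form. The fallback sets out from 14 and returns at 17, making the rings one at a time. The enol ether of 14 alone is hydrolysed (pyridinium p-toluenesulfonate, wet acetone, 0 °C) to (6E,8R,9Z)-2,6,10-trimethyl-8-[(triethylsilyl)oxy]dodeca-6,9-diene-3,11-dione F1. TiCl4 at −78 °C then closes only the five-membered ring by a ketone–olefin Prins reaction with chloride capture, giving the monocyclic tertiary chloride (cyclopentanol carrying C7–Cl and the Z-enone side chain) F2. TMSOTf/Et3N converts its methyl ketone and tertiary alcohol into the trimethylsilyl dienol ether and silyl ether F3. TiCl4 re-ionises the chloride and the silyl dienol ether alkylates the tertiary cation (Reetz-type α-tert-alkylation) to the bicyclic bis-silyl ether F4, which 1 M HCl in THF converts to 17. The ring fusion is then no longer fixed by anti addition and the isomers would have to be separated.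

Step 7. The enantioselectivity with two functionalised partners is uncertain and the dienal is acid-sensitive. The fallback sets out from 7 and 13 and returns at 14: the coupling is run without chiral ligand (CrCl2 3 equiv, NiCl2 1 mol%, DMF; then TESCl, imidazole) to give racemic (6E,9Z)-11-ethoxy-2,6,10-trimethyl-8-[(triethylsilyl)oxy]dodeca-6,9,11-trien-3-one F5. The enantiomers are separated by preparative HPLC on a chiral stationary phase (hexane/2-propanol with 0.1% Et3N), and the 8R enantiomer is 14.

Step 9. The 6-OH is hindered and pyrrolidine could add to the enone. The fallback sets out from 17 and returns at 20, building the cinnamate on the alcohol instead of coupling it. Meldrum's acid in toluene at 90 °C gives the hydrogen malonate of 17 F6. Knoevenagel–Doebner condensation with 4-hydroxybenzaldehyde (pyridine, cat. piperidine, 50 °C) then gives 20 directly, E-selective and with the phenol free.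

Further compounds
F1 | step 8 | (6E,8R,9Z)-2,6,10-trimethyl-8-[(triethylsilyl)oxy]dodeca-6,9-diene-3,11-dione | CC(=O)/C(C)=C\[C@H](O[Si](CC)(CC)CC)/C=C(\C)CCC(=O)C(C)C
F2 | step 8 | (3Z,5S)-5-[(1S,2R)-5-chloro-2-hydroxy-5-methyl-2-(propan-2-yl)cyclopentyl]-3-methyl-5-[(triethylsilyl)oxy]pent-3-en-2-one (C–Cl epimers) | CC(=O)/C(C)=C\[C@H](O[Si](CC)(CC)CC)[C@@H]1C(C)(Cl)CC[C@@]1(O)C(C)C
F3 | step 8 | trimethylsilyl dienol ether and tertiary trimethylsilyl ether of F2 | C=C(O[Si](C)(C)C)/C(C)=C\[C@H](O[Si](CC)(CC)CC)[C@@H]1C(C)(Cl)CC[C@@]1(O[Si](C)(C)C)C(C)C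
F4 | step 8 | 6α-[(triethylsilyl)oxy]-4β-[(trimethylsilyl)oxy]dauc-7-en-9-one | CC1=C[C@H](O[Si](CC)(CC)CC)[C@@H]2[C@](C)(CC[C@@]2(O[Si](C)(C)C)C(C)C)CC1=O
F5 | step 7 | racemic (6E,9Z)-11-ethoxy-2,6,10-trimethyl-8-[(triethylsilyl)oxy]dodeca-6,9,11-trien-3-one | C=C(OCC)/C(C)=C\C(O[Si](CC)(CC)CC)/C=C(\C)CCC(=O)C(C)C
F6 | step 9 | 4β-hydroxy-9-oxodauc-7-en-6α-yl hydrogen malonate | CC1=C[C@H](OC(=O)CC(=O)O)[C@@H]2[C@](C)(CC[C@@]2(O)C(C)C)CC1=O
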